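**Plan**
1. Retrosynthesis: the two C–C bonds of the oxygen-bridged six-membered ring are cut first (retro-Diels–Alder), giving a 1-aryl isobenzofuran and a cyclopenta[b]chromone with a C2=C3 double bond in its five-membered ring; that ring is then opened between its carbinol carbon C-1 and the pyranone carbon C-9a.
2. Enabling feature: C-9a is the β-carbon of the ring enol ether (O–C=C) of the 4-pyranone and so a π-nucleophile; it lies three atoms from C-1, whose OH and CO2Me are the footprint of an α-keto ester that binds a chiral Lewis acid at two points.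
3. Chromone half: 3,5-dihydroxybenzyl alcohol → aryl methyl ketone → 2-substituted chromone (lactone Claisen, cyclodehydration) → keto ester → enantioselective closure of the five-membered ring → C-3 selenide.
4. Isobenzofuran half: 4-methoxy-2-methylphenol → phthalide (ortho-formylation, directed metalation/CO2) → aryllithium addition → lactol.
5. Union: selenoxide elimination unveils the cyclopentadiene, the isobenzofuran traps it in an exo Diels–Alder reaction (oxygen-bridged bicycle formed last), and zerovalent palladium removes all five allyl-type groups.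
6. Stereochemistry: C-1 from the ligand in the ring closure; the other four centres from C-1 in the cycloaddition (face anti to CO2Me, exo, regiochemistry by polarity and sterics).

Key step: step 7

Remark: the chromone-derived tricycle is numbered as cyclopenta[b]chromene (C-1 carbinol carbon; C-2 and C-3 the CH2 carbons; C-3a; O-4; C-9 carbonyl; C-9a). Lactol 27 is a ring–chain tautomeric hemiketal drawn closed, and selenide 13 is used as a mixture of C-3 epimers.

**Step 1**
Reactants: 1 3,5-dihydroxybenzyl alcohol
Product: 2 1,3-bis(methoxymethoxy)-5-[(methoxymethoxy)methyl]benzene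
Conditions: MOMCl (3.6 equiv), i-Pr2NEt, CH2Cl2, 0 → 40 °C
Reagents that add atoms: chloromethyl methyl ether (COCCl)
Why: Acetal-type etherification of both phenols and the benzylic alcohol should proceed cleanly, and the two aryl OMOM groups later direct metalation to the carbon between them.

**Step 2**
Reactants: 2 1,3-bis(methoxymethoxy)-5-[(methoxymethoxy)methyl]benzene
Product: 4 1-[2,6-bis(methoxymethoxy)-4-[(methoxymethoxy)methyl]phenyl]ethan-1-one, via aryllithium 3 (not isolated)
Conditions: n-BuLi, THF, 0 °C; then MeC(O)N(OMe)Me, −78 °C → rt; aq. NH4Cl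
Reagents that add atoms: N-methoxy-N-methylacetamide (CC(=O)N(C)OC)
Why: Directed ortho-metalation should occur at the C–H flanked by two OMOM groups, and the Weinreb amide stops the acylation at the ketone.

**Step 3**
Reactants: 4 1-[2,6-bis(methoxymethoxy)-4-[(methoxymethoxy)methyl]phenyl]ethan-1-one; 5 (S)-5-oxotetrahydrofuran-2-carboxylic acid
Product: 7 methyl (2S)-2-hydroxy-4-[5-hydroxy-7-(hydroxymethyl)-4-oxo-4H-chromen-2-yl]butanoate, via diketo acid 6 (not isolated)
Conditions: 4 with LiN(SiMe3)2 (1.1 equiv) and 5 with LiN(SiMe3)2 (1.0 equiv), THF, −78 °C, combined, −78 → 25 °C; then conc. HCl, MeOH, 60 °C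
Reagents that add atoms: methanol (CO)
Why: Claisen-type acylation of the ketone enolate can only take place at the lactone carbonyl (the carboxylate is inert and the ring-opened alkoxide deprotonates the 1,3-diketone), and acid then removes the MOM groups, closes the chromone by cyclodehydration and esterifies the acid, the (S) carbinol being only a placeholder that is oxidised in step 6.

**Step 4**
Reactants: 7 methyl (2S)-2-hydroxy-4-[5-hydroxy-7-(hydroxymethyl)-4-oxo-4H-chromen-2-yl]butanoate
Product: 8 methyl (2S)-4-[5-(allyloxy)-7-(hydroxymethyl)-4-oxo-4H-chromen-2-yl]-2-hydroxybutanoate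
Conditions: allyl bromide, K2CO3, DMF, 50 °C
Reagents that add atoms: allyl bromide (C=CCBr)
Why: Williamson etherification should touch only the phenol, the one OH that K2CO3 deprotonates, and removing the hydrogen bond to the C-4 carbonyl makes the pyranone more electron-rich for step 7.

**Step 5**
Reactants: 8 methyl (2S)-4-[5-(allyloxy)-7-(hydroxymethyl)-4-oxo-4H-chromen-2-yl]-2-hydroxybutanoate
Product: 9 methyl (2S)-4-[5-(allyloxy)-7-({[(allyloxy)carbonyl]oxy}methyl)-4-oxo-4H-chromen-2-yl]-2-hydroxybutanoate
Conditions: allyl chloroformate (1.1 equiv), pyridine, CH2Cl2, −20 °C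
Reagents that add atoms: allyl chloroformate (C=CCOC(=O)Cl)
Why: Acylation at low temperature should select the unhindered primary alcohol over the deactivated secondary α-hydroxy ester hydroxyl.

**Step 6**
Reactants: 9 methyl (2S)-4-[5-(allyloxy)-7-({[(allyloxy)carbonyl]oxy}methyl)-4-oxo-4H-chromen-2-yl]-2-hydroxybutanoate
Product: 10 methyl 4-[5-(allyloxy)-7-({[(allyloxy)carbonyl]oxy}methyl)-4-oxo-4H-chromen-2-yl]-2-oxobutanoate
Conditions: Dess–Martin periodinane, CH2Cl2, 0 °C → rt
Reagents that add atoms: none
Why: Dess–Martin oxidation of an α-hydroxy ester to the α-keto ester is reliable under neutral conditions that spare the allyl ether and the carbonate.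

**Step 7**
Reactants: 10 methyl 4-[5-(allyloxy)-7-({[(allyloxy)carbonyl]oxy}methyl)-4-oxo-4H-chromen-2-yl]-2-oxobutanoate
Product: 11 methyl (1S)-8-(allyloxy)-6-({[(allyloxy)carbonyl]oxy}methyl)-1-hydroxy-9-oxo-1,2,3,9-tetrahydrocyclopenta[b]chromene-1-carboxylate
Conditions: CuCl2 (10 mol%), AgSbF6 (20 mol%), (S,S)-2,2′-isopropylidenebis(4-tert-butyl-2-oxazoline) (11 mol%), 4 Å MS, CH2Cl2, 0 → 25 °C
Reagents that add atoms: none
Why: Proposed new method: the 1,2-dicarbonyl unit of 10 binds the divalent copper bis(oxazoline) complex as a five-membered chelate, the activated ketone carbon is attacked by C-3 of the 4-pyranone (the β-carbon of the ring enol ether and the only π-nucleophilic carbon three atoms away), and the oxygen-stabilised cation then loses H-3 to restore the chromone, so the step is a Friedel–Crafts hydroxyalkylation that can also be read as a carbonyl–ene reaction followed by tautomerisation. The closest known reactions are the copper bis(oxazoline)-catalysed enantioselective intramolecular carbonyl–ene cyclisation of unsaturated α-keto esters, the same catalysts in Friedel–Crafts hydroxyalkylations of heteroarenes with pyruvate-type esters, and the acid-mediated Bougault cyclisation of 4-aryl-2-oxobutanoates to indene carboxylates; chromone C-3 is the usual site of electrophilic attack but has not been used in this reaction. The five-membered ring closes in a 5-exo-trig mode at the carbonyl group, with the C2=C3 bond of the pyranone inside the new ring as in indanol-forming arene cyclisations. The only new stereocentre, C-1, is set by the ligand: in the square-planar chelate the tert-butyl group of the (S,S)-ligand should cover the Re face of the ketone, so that C-3 adds to the Si face and gives the (1S) alcohol (the enantiomeric ligand would be used if the sense proved opposite). The step needs enantioface selection and chemoselectivity over enolisation or self-aldol reaction of the keto ester and over dehydration of the tertiary alcohol, and these should be secured by the two-point binding, the three-atom tether, the non-basic medium and the ester group that disfavours ionisation at C-1.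

**Step 8**
Reactants: 11 methyl (1S)-8-(allyloxy)-6-({[(allyloxy)carbonyl]oxy}methyl)-1-hydroxy-9-oxo-1,2,3,9-tetrahydrocyclopenta[b]chromene-1-carboxylate
Product: 13 methyl (1S)-8-(allyloxy)-6-({[(allyloxy)carbonyl]oxy}methyl)-1-hydroxy-9-oxo-3-(phenylselanyl)-1,2,3,9-tetrahydrocyclopenta[b]chromene-1-carboxylate, via dilithium dienolate 12 (not isolated)
Conditions: LiN(i-Pr)2 (2.2 equiv), THF, −78 °C; PhSeBr, −78 °C; AcOH
Reagents that add atoms: phenylselenyl bromide (Br[Se]c1ccccc1)
Why: After the alkoxide forms, the vinylogous C-3 protons of the 2-alkyl-4-pyranone are the most acidic, and selenenylation of the extended enolate should occur at this γ-carbon because the α-carbon C-9a is fully substituted; the new C-3 centre needs no control since step 17 destroys it.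

**Step 9**
Reactants: 14 4-methoxy-2-methylphenol
Product: 15 2-hydroxy-5-methoxy-3-methylbenzaldehyde
Conditions: MgCl2, Et3N, (CH2O)n, MeCN, reflux
Reagents that add atoms: formaldehyde as paraformaldehyde (C=O)
Why: The magnesium phenoxide-mediated ortho-formylation (Casiraghi–Skattebøl) is ortho-specific and the phenol has only one free ortho position, which fixes the later CH2 carbon next to the oxygen that will carry the side chain.

**Step 10**
Reactants: 15 2-hydroxy-5-methoxy-3-methylbenzaldehyde; 16 4-bromo-2-methylbutan-2-ol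
Product: 17 2-(3-hydroxy-3-methylbutoxy)-5-methoxy-3-methylbenzaldehyde
Conditions: K2CO3, DMF, 60 °C
Reagents that add atoms: none
Why: Williamson etherification of the only phenol with the primary bromide installs the complete side chain with its tertiary alcohol left free.

**Step 11**
Reactants: 17 2-(3-hydroxy-3-methylbutoxy)-5-methoxy-3-methylbenzaldehyde
Product: 18 4-[2-(hydroxymethyl)-4-methoxy-6-methylphenoxy]-2-methylbutan-2-ol
Conditions: NaBH4, MeOH, 0 °C
Reagents that add atoms: none
Why: Borohydride reduction of the aldehyde gives the benzylic alcohol that serves as directing group and as lactone oxygen in step 12.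

**Step 12**
Reactants: 18 4-[2-(hydroxymethyl)-4-methoxy-6-methylphenoxy]-2-methylbutan-2-ol
Product: 21 4-(3-hydroxy-3-methylbutoxy)-7-methoxy-5-methyl-2-benzofuran-1(3H)-one, via triply lithiated arene 19 (not isolated), via hydroxy acid 20 (not isolated)
Conditions: n-BuLi (3.3 equiv), TMEDA, Et2O/hexane, 0 °C → rt; CO2, −78 °C; aq. HCl
Reagents that add atoms: carbon dioxide (O=C=O)
Why: Directed ortho-metalation should occur at the ring carbon between CH2OLi and OMe (two cooperating directing groups), and carboxylation followed by acidification lactonises to the phthalide with its carbonyl next to the methoxy-bearing carbon.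

**Step 13**
Reactants: 21 4-(3-hydroxy-3-methylbutoxy)-7-methoxy-5-methyl-2-benzofuran-1(3H)-one
Product: 22 7-hydroxy-4-(3-hydroxy-3-methylbutoxy)-5-methyl-2-benzofuran-1(3H)-one
Conditions: LiCl, DMF, 140 °C; aq. HCl
Reagents that add atoms: none
Why: Chloride demethylates only the ether whose phenoxide is conjugated with the ortho lactone carbonyl, the neutral medium spares the tertiary alcohol, and any chloride opening of the lactone at its CH2 group is reversed by the carboxylate.

**Step 14**
Reactants: 22 7-hydroxy-4-(3-hydroxy-3-methylbutoxy)-5-methyl-2-benzofuran-1(3H)-one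
Product: 23 7-(allyloxy)-4-(3-hydroxy-3-methylbutoxy)-5-methyl-2-benzofuran-1(3H)-one
Conditions: allyl bromide, K2CO3, DMF, 60 °C
Reagents that add atoms: allyl bromide (C=CCBr)
Why: Williamson allylation of the single phenol gives a protecting group that survives aryllithium addition and is removed under neutral conditions at the end.

**Step 15**
Reactants: 24 2-bromobenzene-1,3-diol
Product: 25 2-bromo-1,3-bis(allyloxy)benzene
Conditions: allyl bromide (2.4 equiv), K2CO3, acetone, reflux
Reagents that add atoms: allyl bromide (C=CCBr)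
Why: Double Williamson allylation of both phenols is routine and leaves the bromide for halogen–metal exchange.

**Step 16**
Reactants: 25 2-bromo-1,3-bis(allyloxy)benzene; 23 7-(allyloxy)-4-(3-hydroxy-3-methylbutoxy)-5-methyl-2-benzofuran-1(3H)-one
Product: 27 1-[2,6-bis(allyloxy)phenyl]-7-(allyloxy)-4-(3-hydroxy-3-methylbutoxy)-5-methyl-1,3-dihydro-2-benzofuran-1-ol, via aryllithium 26 (not isolated)
Conditions: 25, n-BuLi, THF, −78 °C; then 23 (0.45 equiv), −78 °C; aq. NH4Cl
Reagents that add atoms: none
Why: Bromine–lithium exchange at −78 °C is faster than any attack on the allyl ethers; one equivalent of the aryllithium deprotonates the tertiary alcohol and the second adds once to the lactone, since the hindered tetrahedral lithium hemiketal does not collapse, giving the lactol that is the standard isobenzofuran precursor.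

**Step 17**
Reactants: 13 methyl (1S)-8-(allyloxy)-6-({[(allyloxy)carbonyl]oxy}methyl)-1-hydroxy-9-oxo-3-(phenylselanyl)-1,2,3,9-tetrahydrocyclopenta[b]chromene-1-carboxylate; 27 1-[2,6-bis(allyloxy)phenyl]-7-(allyloxy)-4-(3-hydroxy-3-methylbutoxy)-5-methyl-1,3-dihydro-2-benzofuran-1-ol
Product: 31 O-allyl/allyl carbonate-protected aspergichromone A (exo cycloadduct; 1S 2R 3R; bridgehead CH R; aryl-bearing bridgehead S), via selenoxide 28 (not isolated), via cyclopentadiene 29 (not isolated), via isobenzofuran 30 (not isolated)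
Conditions: (a) 13, H2O2 (30%), pyridine, CH2Cl2, 0 → 20 °C, aqueous wash; (b) 27 (1.5 equiv), TsOH·H2O (5 mol%), 4 Å MS, toluene, 20 °C, then Et3N; (c) solutions combined under Ar in the dark, 20 → 50 °C
Reagents that add atoms: none
Why: Selenoxide syn-elimination can take hydrogen only from C-2 (the competing [2,3]-shift would break the pyranone conjugation and is reversible) and unveils cyclopentadiene 29, acid-catalysed 1,4-dehydration of lactol 27 gives isobenzofuran 30, and their Diels–Alder reaction should join the unsubstituted furan carbon to C-2 (the electrophilic δ-carbon of the dienone, next to the quaternary centre) and the aryl-bearing furan carbon to C-3, on the face carrying the small 1-OH (anti to CO2Me, with an O–H···O contact to the furan oxygen) and in the exo orientation that keeps the benzo ring and its peri alkoxy chain away from the chromone, so that the (1S) centre sets the four new stereocentres.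

**Step 18**
Reactants: 31 O-allyl/allyl carbonate-protected aspergichromone A
Product: 32 aspergichromone A
Conditions: Pd(PPh3)4 (10 mol%), morpholine, THF, 20 °C
Reagents that add atoms: none
Why: Tsuji–Trost deallylation, in which zerovalent palladium ionises the four aryl allyl ethers and the allyl carbonate and morpholine traps the allyl groups, is neutral and should leave the acid-labile bis-benzylic ether bridge, the ester, the tertiary alcohols and all five stereocentres untouched.

**Compound list**
1 | 3,5-dihydroxybenzyl alcohol | OCc1cc(O)cc(O)c1 | starting material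
2 | 1,3-bis(methoxymethoxy)-5-[(methoxymethoxy)methyl]benzene | COCOCc1cc(OCOC)cc(OCOC)c1 | intermediate
3 | [2,6-bis(methoxymethoxy)-4-[(methoxymethoxy)methyl]phenyl]lithium (formed in the flask) | [Li]c1c(OCOC)cc(COCOC)cc1OCOC | intermediate
4 | 1-[2,6-bis(methoxymethoxy)-4-[(methoxymethoxy)methyl]phenyl]ethan-1-one | CC(=O)c1c(OCOC)cc(COCOC)cc1OCOC | intermediate
5 | (S)-5-oxotetrahydrofuran-2-carboxylic acid | O=C1CC[C@@H](C(=O)O)O1 | starting material
6 | (2S)-7-[2,6-bis(methoxymethoxy)-4-[(methoxymethoxy)methyl]phenyl]-2-hydroxy-5,7-dioxoheptanoic acid (lithium salt in the flask) | O=C(O)[C@@H](O)CCC(=O)CC(=O)c1c(OCOC)cc(COCOC)cc1OCOC | intermediate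
7 | methyl (2S)-2-hydroxy-4-[5-hydroxy-7-(hydroxymethyl)-4-oxo-4H-chromen-2-yl]butanoate | COC(=O)[C@@H](O)CCc1cc(=O)c2c(O)cc(CO)cc2o1 | intermediate
8 | methyl (2S)-4-[5-(allyloxy)-7-(hydroxymethyl)-4-oxo-4H-chromen-2-yl]-2-hydroxybutanoate | COC(=O)[C@@H](O)CCc1cc(=O)c2c(OCC=C)cc(CO)cc2o1 | intermediate
9 | methyl (2S)-4-[5-(allyloxy)-7-({[(allyloxy)carbonyl]oxy}methyl)-4-oxo-4H-chromen-2-yl]-2-hydroxybutanoate | COC(=O)[C@@H](O)CCc1cc(=O)c2c(OCC=C)cc(COC(=O)OCC=C)cc2o1 | intermediate
10 | methyl 4-[5-(allyloxy)-7-({[(allyloxy)carbonyl]oxy}methyl)-4-oxo-4H-chromen-2-yl]-2-oxobutanoate | COC(=O)C(=O)CCc1cc(=O)c2c(OCC=C)cc(COC(=O)OCC=C)cc2o1 | intermediate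
11 | methyl (1S)-8-(allyloxy)-6-({[(allyloxy)carbonyl]oxy}methyl)-1-hydroxy-9-oxo-1,2,3,9-tetrahydrocyclopenta[b]chromene-1-carboxylate | COC(=O)[C@@]1(O)c2c(oc3cc(COC(=O)OCC=C)cc(OCC=C)c3c2=O)CC1 | intermediate
12 | dilithium alkoxide/dienolate of 11, (1S) (formed in the flask) | COC(=O)[C@]1(O[Li])CC=C2Oc3cc(COC(=O)OCC=C)cc(OCC=C)c3C(O[Li])=C12 | intermediate
13 | methyl (1S)-8-(allyloxy)-6-({[(allyloxy)carbonyl]oxy}methyl)-1-hydroxy-9-oxo-3-(phenylselanyl)-1,2,3,9-tetrahydrocyclopenta[b]chromene-1-carboxylate (C-3 epimers) | COC(=O)[C@@]1(O)c2c(oc3cc(COC(=O)OCC=C)cc(OCC=C)c3c2=O)C([Se]c2ccccc2)C1 | intermediate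
14 | 4-methoxy-2-methylphenol | COc1ccc(O)c(C)c1 | starting material
15 | 2-hydroxy-5-methoxy-3-methylbenzaldehyde | COc1cc(C)c(O)c(C=O)c1 | intermediate
16 | 4-bromo-2-methylbutan-2-ol | CC(C)(O)CCBr | starting material
17 | 2-(3-hydroxy-3-methylbutoxy)-5-methoxy-3-methylbenzaldehyde | COc1cc(C)c(OCCC(C)(C)O)c(C=O)c1 | intermediate
18 | 4-[2-(hydroxymethyl)-4-methoxy-6-methylphenoxy]-2-methylbutan-2-ol | COc1cc(C)c(OCCC(C)(C)O)c(CO)c1 | intermediate
19 | triply lithiated 18, aryl C–Li between CH2OLi and OMe (formed in the flask) | COc1cc(C)c(OCCC(C)(C)O[Li])c(CO[Li])c1[Li] | intermediate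
20 | 3-(3-hydroxy-3-methylbutoxy)-2-(hydroxymethyl)-6-methoxy-4-methylbenzoic acid (formed in the flask) | COc1cc(C)c(OCCC(C)(C)O)c(CO)c1C(=O)O | intermediate
21 | 4-(3-hydroxy-3-methylbutoxy)-7-methoxy-5-methyl-2-benzofuran-1(3H)-one | COc1cc(C)c(OCCC(C)(C)O)c2COC(=O)c12 | intermediate
22 | 7-hydroxy-4-(3-hydroxy-3-methylbutoxy)-5-methyl-2-benzofuran-1(3H)-one | O=C1OCc2c(OCCC(C)(C)O)c(C)cc(O)c12 | intermediate
23 | 7-(allyloxy)-4-(3-hydroxy-3-methylbutoxy)-5-methyl-2-benzofuran-1(3H)-one | O=C1OCc2c(OCCC(C)(C)O)c(C)cc(OCC=C)c12 | intermediate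
24 | 2-bromobenzene-1,3-diol | Oc1cccc(O)c1Br | starting material
25 | 2-bromo-1,3-bis(allyloxy)benzene | C=CCOc1cccc(OCC=C)c1Br | intermediate
26 | [2,6-bis(allyloxy)phenyl]lithium (formed in the flask) | [Li]c1c(OCC=C)cccc1OCC=C | intermediate
27 | 1-[2,6-bis(allyloxy)phenyl]-7-(allyloxy)-4-(3-hydroxy-3-methylbutoxy)-5-methyl-1,3-dihydro-2-benzofuran-1-ol (racemic hemiketal) | OC1(c2c(OCC=C)cccc2OCC=C)OCc2c(OCCC(C)(C)O)c(C)cc(OCC=C)c21 | intermediate
28 | selenoxide of 13, (1S) (formed in the flask) | COC(=O)[C@@]1(O)c2c(oc3cc(COC(=O)OCC=C)cc(OCC=C)c3c2=O)C([Se](=O)c2ccccc2)C1 | intermediate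
29 | methyl (1S)-8-(allyloxy)-6-({[(allyloxy)carbonyl]oxy}methyl)-1-hydroxy-9-oxo-1,9-dihydrocyclopenta[b]chromene-1-carboxylate (formed in the flask) | COC(=O)[C@@]1(O)c2c(oc3cc(COC(=O)OCC=C)cc(OCC=C)c3c2=O)C=C1 | intermediate
30 | 4-{[1-[2,6-bis(allyloxy)phenyl]-7-(allyloxy)-5-methyl-2-benzofuran-4-yl]oxy}-2-methylbutan-2-ol (isobenzofuran, formed in the flask) | C=CCOc1cccc(OCC=C)c1-c1occ2c(OCCC(C)(C)O)c(C)cc(OCC=C)c12 | intermediate
31 | O-allyl/allyl carbonate-protected aspergichromone A: exo cycloadduct of 29 and 30, carbinol C-1 (S), ring-fusion carbons C-2 (R) and C-3 (R), bridgehead CH (R) on C-2, aryl-bearing bridgehead (S) on C-3, four aryl allyl ethers and one allyl carbonate | COC(=O)[C@@]1(O)c2c(oc3cc(COC(=O)OCC=C)cc(OCC=C)c3c2=O)[C@H]2[C@@H]1[C@H]1O[C@]2(c2c(OCC=C)cccc2OCC=C)c2c(OCC=C)cc(C)c(OCCC(C)(C)O)c21 | intermediate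
32 | aspergichromone A | COC(=O)[C@@]1(O)c2c(oc3cc(CO)cc(O)c3c2=O)[C@H]2[C@@H]1[C@H]1O[C@]2(c2c(O)cccc2O)c2c(O)cc(C)c(OCCC(C)(C)O)c21 | target

**Totals**
Total step count: 18.
Longest linear sequence: 10 steps (steps 1–8, 17, 18, from 3,5-dihydroxybenzyl alcohol).

**Steps most likely to fail**

Step 7 (Proposed new method). C-3 of the chromone may be too weak a nucleophile for the copper-bound keto ester, so that enolisation and self-condensation of the keto ester outrun ring closure, or the ring may close with poor enantioface selection. The fallback uses known chemistry: it sets out from 4 (with 5) and returns at 11. The lithium diketonate 6 would be brominated in the flask at its central carbon with NBS to give the bromo diketone F1, and HCl/MeOH would then close the 3-bromochromone F2, which carries the halogen on the carbon that must bond. TBSCl/imidazole would protect the primary alcohol as the silyl ether F3, and Dess–Martin oxidation would give the bromo keto ester F4. The known palladium-catalysed intramolecular addition of an aryl halide to a ketone, which is enantioselective for α-keto amides with DifluorPhos-type ligands (Pd(OAc)2, (R)-DifluorPhos, Et3N, 1-hexanol as hydride donor, toluene, 80 °C), would close the ring to the tricycle F5. Allylation of the phenol (allyl bromide, K2CO3) to the allyl ether F6, desilylation with HF·pyridine to the primary alcohol F7 and allyl chloroformate/pyridine would return to 11.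

Step 17. The transient cyclopentadiene is both diene and dienophile and may dimerise before it meets the isobenzofuran, and under kinetic control the exo/endo and facial selectivity may be eroded. The fallback sets out from 11 and returns at 31. The dianion 12 would be quenched with PhSSPh to give the phenyl sulfide F8, which mCPBA at −78 °C oxidises to the isolable sulfoxide F9. Heating F9 with lactol 27 and a trace of acid at 80–90 °C releases the diene slowly by sulfoxide syn-elimination into an excess of the isobenzofuran, under conditions where the cycloaddition is reversible, so the diene never accumulates and the thermodynamic exo adduct 31 should result.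

Step 8. Formation of the dianion may be incomplete, the selenium electrophile may be taken up at oxygen or at C-9a, or the lithium alkoxide may attack the carbonate. The fallback sets out from 11 and returns at 13. Soft enolisation with Me3SiOTf/Et3N would give the bis(trimethylsilyl) dienol ether F10, which PhSeCl attacks at the exocyclic γ-carbon C-3 in a vinylogous Mukaiyama-type selenenylation; mild methanolysis of the tertiary silyl ether then gives 13 without any strong base.

**Further compounds**
F1 | step 7 | (2S)-7-[2,6-bis(methoxymethoxy)-4-[(methoxymethoxy)methyl]phenyl]-6-bromo-2-hydroxy-5,7-dioxoheptanoic acid | O=C(O)[C@@H](O)CCC(=O)C(Br)C(=O)c1c(OCOC)cc(COCOC)cc1OCOC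
F2 | step 7 | methyl (2S)-4-[3-bromo-5-hydroxy-7-(hydroxymethyl)-4-oxo-4H-chromen-2-yl]-2-hydroxybutanoate | COC(=O)[C@@H](O)CCc1oc2cc(CO)cc(O)c2c(=O)c1Br
F3 | step 7 | methyl (2S)-4-[3-bromo-7-({[tert-butyl(dimethyl)silyl]oxy}methyl)-5-hydroxy-4-oxo-4H-chromen-2-yl]-2-hydroxybutanoate | COC(=O)[C@@H](O)CCc1oc2cc(CO[Si](C)(C)C(C)(C)C)cc(O)c2c(=O)c1Br
F4 | step 7 | methyl 4-[3-bromo-7-({[tert-butyl(dimethyl)silyl]oxy}methyl)-5-hydroxy-4-oxo-4H-chromen-2-yl]-2-oxobutanoate | COC(=O)C(=O)CCc1oc2cc(CO[Si](C)(C)C(C)(C)C)cc(O)c2c(=O)c1Br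
F5 | step 7 | methyl (1S)-6-({[tert-butyl(dimethyl)silyl]oxy}methyl)-1,8-dihydroxy-9-oxo-1,2,3,9-tetrahydrocyclopenta[b]chromene-1-carboxylate | COC(=O)[C@@]1(O)c2c(oc3cc(CO[Si](C)(C)C(C)(C)C)cc(O)c3c2=O)CC1
F6 | step 7 | methyl (1S)-8-(allyloxy)-6-({[tert-butyl(dimethyl)silyl]oxy}methyl)-1-hydroxy-9-oxo-1,2,3,9-tetrahydrocyclopenta[b]chromene-1-carboxylate | COC(=O)[C@@]1(O)c2c(oc3cc(CO[Si](C)(C)C(C)(C)C)cc(OCC=C)c3c2=O)CC1
F7 | step 7 | methyl (1S)-8-(allyloxy)-1-hydroxy-6-(hydroxymethyl)-9-oxo-1,2,3,9-tetrahydrocyclopenta[b]chromene-1-carboxylate | COC(=O)[C@@]1(O)c2c(oc3cc(CO)cc(OCC=C)c3c2=O)CC1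
F8 | step 17 | methyl (1S)-8-(allyloxy)-6-({[(allyloxy)carbonyl]oxy}methyl)-1-hydroxy-9-oxo-3-(phenylsulfanyl)-1,2,3,9-tetrahydrocyclopenta[b]chromene-1-carboxylate | COC(=O)[C@@]1(O)c2c(oc3cc(COC(=O)OCC=C)cc(OCC=C)c3c2=O)C(Sc2ccccc2)C1
F9 | step 17 | methyl (1S)-8-(allyloxy)-6-({[(allyloxy)carbonyl]oxy}methyl)-1-hydroxy-9-oxo-3-(phenylsulfinyl)-1,2,3,9-tetrahydrocyclopenta[b]chromene-1-carboxylate | COC(=O)[C@@]1(O)c2c(oc3cc(COC(=O)OCC=C)cc(OCC=C)c3c2=O)C(S(=O)c2ccccc2)C1
F10 | step 8 | methyl (1S)-8-(allyloxy)-6-({[(allyloxy)carbonyl]oxy}methyl)-1,9-bis[(trimethylsilyl)oxy]-1,2-dihydrocyclopenta[b]chromene-1-carboxylate | COC(=O)[C@]1(O[Si](C)(C)C)CC=C2Oc3cc(COC(=O)OCC=C)cc(OCC=C)c3C(O[Si](C)(C)C)=C12
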